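The readings come from a simulation with constants of no real substance, and the scatter is random.

We plan the 1.5 h reading as a question of how far target has decayed, so we reckon in powers of ten.

- violet: substrate 0.16 M; reagent in the second phase 1.5 equiv; run made earlier
- flask: substrate 0.16 M; reagent in the second phase 1.00 equiv; time 1.5 h; volume of the second phase over the first 1.0

- violet (time / min: target / %, substrate / %): 1.33: 12.6, 72.0; 2.50: 27.5, 49.5; 5.00: 46.5, 21.5; 10.0: 55.3, 1.8; 20.0: 42.3, 0

(readings scatter by 0.5 percentage points)

- amounts and yields of target count product in the second phase too
- in the second phase: reagent in the second phase, product in the second phase; everything else is in the first
- charges count per volume of the first phase; a concentration in a rate is the amount of a species over the volume of its own phase; every rate counts per litre of the first phase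
- the earlier runs hold the two phases in the same ratio of volumes as the flask asked about

1. how much target and product in the second phase together there is at 1.5 h, in percent of the substrate charged
2. part of the substrate charged that has reacted at 1.5 h

In the violet run, substrate is down to 1.8% at 10.0 min, and the flask runs 9.00 times as long, so we take its conversion as complete. A target reading of 55.3% takes, at one reagent each, at least 0.553 of the flask's 1.00 equiv, so we don't expect reagent in the second phase to be the limiting reagent and we let the flask follow the violet curve.

But that curve falls: 55.3% becomes 42.3% by 20.0 min, and these two scattered readings give a first-order constant of 0.0268 /min for target and product in the second phase together. We carry the decade time of target, the time it takes to lose one power of ten, 85.8 min. One run can't show whether this decay needs reagent, and we assume it doesn't. From 20.0 min to 1.5 h is 0.816 decades, so our reckoning for the flask is 6.47%.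

The forecast says: “I lean towards reagent-driven over-reaction, hedged downward”; it gives 35% for target and product in the second phase together, and 93% of the substrate reacted.

The flask gives 4.46%, with 100% of the substrate reacted, so it stands 2 percentage points under our reckoning.

    reagent in the reaction phase ⇌ reagent in the second phase, rate k1*([reagent in the reaction phase] - [reagent in the second phase]/K1) per volume of the first phase (partition coefficient = 0.330, kL = 9.60 × 10⁻⁴ /s)
    2 substrate → self-condensation product (k = 0.00740 /M/s)
    substrate + reagent in the reaction phase → target (k = 0.120 /M/s)
    target → over-reaction product (k = 5.30 × 10⁻⁴ /s)
    target → decomposed product (k = 8.60 × 10⁻⁴ /s)
    target ⇌ product in the second phase, rate k6*([target] - [product in the second phase]/K6) per volume of the first phase (partition coefficient = 1.50, kL = 0.0100 /s)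

Changing the reagent charge by itself takes the violet run's 42.4% at its last reading to 40.2%, while changing the time by itself takes it to 4.60%. Now the decade time goes to the flask left until 25 min, which holds 34.8%. The 25.0 min up to a reading at 50 min are 0.291 decades, which gives 17.8%, and the flask read at 50 min holds 15.8%.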